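Remarks on the chemistry: the arene positions are numbered C1 (CH2N), C2 (Br), C3 (OH), C4 (OH), C5 (Br), C6 (Br). Every intermediate with a single stereocentre is used as the racemate, because that centre ends as an sp2 ring carbon.

## Analysis of the target

The target 16 is a hexasubstituted benzene that carries, in ring order, a (2-oxopyrrolidin-1-yl)methyl group at C1, bromine at C2, hydroxyl groups at C3 and C4, and bromine at C5 and C6. The only other ring is the N-alkylated five-membered lactam, joined to the arene through one benzylic CH2. There is no stereocentre, so any sp3 centre created on the way is of no lasting consequence. The sensitive groups are the catechol (easily oxidised to the ortho-quinone, above all as its anion in air), the lactam (opened by forcing acid or base, and weakly C–H acidic at its α-carbon) and the benzylic C–N bond para to the C4 hydroxyl, which could be lost by ipso attack of a strong electrophile. The difficulty is the fully substituted ring: six contiguous substituents of three kinds, with an oxygen pattern and an oxidation level that must be reached without exposing the free catechol to many steps. The strategy rests on reading C3 and C4 as the two carbonyl carbons of an oxalic ester, and C2 and C5 as the two α-carbons of a hexanedioic ester whose C3 bears the CH2N group. The ester carbons then sit on C2 and C5, each ortho to a hydroxyl, exactly where a carboxyl group can later be exchanged for bromine.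

## Retrosynthetic reasoning

The three C–Br bonds of 16 are cut first. Those at C2 and C5 are traced back to C–CO2H bonds and that at C6 to a C–H bond, which leads to the dihydroxy diacid 13. A carboxyl group ortho to a phenolic hydroxyl is displaced by an electrophilic halogen with decarboxylation, and C6–H is para to the C3 hydroxyl, so one halogenating operation should place all three bromines. What is gained is that the two ring carbons flanking the catechol may carry acyl groups throughout the ring construction.

The diacid 13 comes from the dimethyl ester 12 by hydrolysis. The forward reaction has to cleave two ortho-substituted aryl esters without opening the lactam and without oxidising the catecholate.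

The arene 12 is one oxidation level (two electrons) above the carbocycle 10, whose bis-enol already is a cyclohexadiene-diol. The disconnection is therefore a retro-dehydrogenation. The two ester groups make the ring CH positions of 10 enolizable, so the forward step needs only one equivalent of a mild halogen oxidant.

The carbocycle 10 is cut at the C2–C3 and C4–C5 bonds (arene numbering), each between an ester-bearing carbon and a ketone carbon. These are the two bonds a Claisen condensation makes, and cutting both at once releases the symmetrical two-carbon unit 8 and the open-chain diester 7. Cutting here, and not at C1–C2 or C3–C4, keeps the side chain on a saturated chain carbon and lets the ring close under equilibrating base with a stable dienolate as the end point. Because 8 is symmetrical, the branch in 7 cannot give constitutional isomers.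

The diester 7 is the methyl ester of the diacid 6, and a 3-substituted hexanedioic acid is the ozonolytic cleavage product of a 4-substituted cyclohexene. The chain is thus traced to the ring alkene 4, in which the branch point is fixed by the ring and both acid termini arise in one oxidative step.

The lactam 4 is cut at its two C–N bonds, the amide bond and the N–CH2 bond of the five-membered ring. This gives the primary amine 1 and the four-carbon bis-electrophile 2, which combine by N-acylation and then ring closure of the amide anion onto the chloride via 3.

## Alternatives that were turned down

Alternative 1: The arene is cut at C1–C2 and C5–C6 into a four-carbon diene that already carries C2 to C5 with their substituents, 2,5-dibromo-3,4-dimethoxythiophene 1,1-dioxide A2, and a two-carbon alkyne carrying C1 and C6, 1-(3-bromoprop-2-yn-1-yl)pyrrolidin-2-one A3. In the forward sense a [4+2] cycloaddition through the diene termini, followed by cheletropic loss of the sulfonyl bridge, would give 1-[(2,3,6-tribromo-4,5-dimethoxyphenyl)methyl]pyrrolidin-2-one A1, and only cleavage of the two methyl ethers would remain.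
- In its favour: it is the most convergent plan. All six substituents arrive in one step, the symmetry of A2 removes any regiochemical question, and no late halogenation or oxidation is needed.
- Against it: both reacting termini of A2 bear bromine and the dienophile is a disubstituted, weakly polarised alkyne, so a hexasubstituted ring must form through a very crowded transition state. Thiophene dioxides add best as electron-poor dienes to electron-rich or strained partners, and here the two methoxy groups make the diene less electron-poor while the bromoalkyne is not electron-rich. The temperatures this implies threaten A3. A2 itself requires oxidation at sulfur of an electron-rich, halogenated thiophene, which is not a dependable operation.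
- Comparison: on convergence and on step count after the fragments exist it is stronger. The chosen route offers instead a ring formation pulled forward by a thermodynamic sink and built from bulk reagents.

Alternative 2: The catechol 1-[(3,4-dihydroxyphenyl)methyl]pyrrolidin-2-one A4 is recognised as an isomer of 1-[(5-acetylfuran-2-yl)methyl]pyrrolidin-2-one A5. In hot dilute aqueous acid the furan of A5 would open to 1-(2,5,6-trioxoheptyl)pyrrolidin-2-one A7, whose terminal methyl carbon would add to the ketone next to the CH2N group (forming C1–C2), and dehydration and enolization would give A4. Exhaustive electrophilic bromination of the three free positions would finish the synthesis.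
- In its favour: it is clearly the shortest plan. The key step is an isomerisation with no reagent beyond acid and water, and the final bromination has no regiochemical problem because every free position is to be brominated.
- Against it: an acyl-deactivated furan opens only under forcing hydrothermal conditions. A7 has several enolizable carbons, and its 1,4-dicarbonyl portion can close to a five-membered enone or resinify. The furfuryl C–N bond of A5 ionises readily in acid, and hot aqueous acid also attacks the lactam.
- Comparison: in step count it is stronger by a clear margin if its key step works. The chosen route offers a ring closure under mild base in which the lactam is a spectator and only one ring constitution can form.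

Alternative 3: The ring is cut at C3–C4, so that the diester 7 of the chosen route closes across its two ester carbons. Reductive acyloin coupling with an alkali metal and a silyl chloride trap would give the enediol bis-silyl ether 1-{[3,4-bis(trimethylsilyloxy)cyclohex-3-en-1-yl]methyl}pyrrolidin-2-one A6. Two further oxidation levels would then have to be climbed to reach A4, and exhaustive bromination would follow.
- In its favour: it shares 7. A silyl-trapped six-membered acyloin closure is dependable and is not troubled by Dieckmann condensation. No carboxyl groups need to be removed later, so ester hydrolysis is avoided.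
- Against it: the ring arrives two oxidation levels below the arene and without ester groups to acidify the ring CH positions, so aromatisation depends on harsher dehydrogenation. The dissolving metal may also engage the lactam carbonyl, and A6 is sensitive to hydrolysis.
- Comparison: from 7 onward the step count is about equal. In the chosen route the same ester groups drive the ring closure thermodynamically, reduce the aromatisation to one mild two-electron oxidation, and are then exchanged for two of the three bromines. Because the precursor is common, this closure is kept as the fallback for the key step.

Key step: step 4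

## Route

Step 1
Reactants: 1 cyclohex-3-en-1-ylmethanamine (racemic); 2 4-chlorobutanoyl chloride
Product: 4 1-(cyclohex-3-en-1-ylmethyl)pyrrolidin-2-one (racemic), via 4-chloro-N-(cyclohex-3-en-1-ylmethyl)butanamide 3 (not isolated)
Conditions: Et3N (1.1 equiv), THF, 0 °C; filter; then KOtBu (1.2 equiv), THF, 0 °C → rt
Reagents that add atoms: none
Why: N-acylation of the primary amine by the acid chloride, then intramolecular N-alkylation of the amide anion by the primary chloride (5-exo-tet lactamisation), the standard two-stage pyrrolidinone synthesis. The N–H is far more acidic than the α-CH2, so lactam formation should prevail over cyclopropane formation.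

Step 2
Reactants: 4 1-(cyclohex-3-en-1-ylmethyl)pyrrolidin-2-one
Product: 6 3-[(2-oxopyrrolidin-1-yl)methyl]hexanedioic acid (racemic), via 1-[(7,8,9-trioxabicyclo[4.2.1]nonan-3-yl)methyl]pyrrolidin-2-one 5 (not isolated)
Conditions: O3, CH2Cl2, −78 °C; then HCO2H, 30% H2O2, warm to 70 °C (CH2Cl2 distilled off)
Reagents that add atoms: ozone, [O-][O+]=O; hydrogen peroxide, OO
Why: Criegee ozonolysis of the ring alkene to the ozonide 5 (partly oligomeric), then oxidative work-up with performic acid formed in the flask, which should take both termini to carboxylic acids. The tertiary lactam has no site that ozone or a peracid attacks at these temperatures.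

Step 3
Reactants: 6 3-[(2-oxopyrrolidin-1-yl)methyl]hexanedioic acid
Product: 7 dimethyl 3-[(2-oxopyrrolidin-1-yl)methyl]hexanedioate (racemic)
Conditions: MeOH, H2SO4 (cat.), reflux
Reagents that add atoms: methanol, CO
Why: Fischer esterification of two unhindered aliphatic acids in excess methanol. The five-membered lactam should not be opened by methanol under catalytic acid, since ring closure is favoured at equilibrium.

Step 4
Reactants: 7 dimethyl 3-[(2-oxopyrrolidin-1-yl)methyl]hexanedioate; 8 dimethyl oxalate
Product: 10 dimethyl 2,3-dioxo-5-[(2-oxopyrrolidin-1-yl)methyl]cyclohexane-1,4-dicarboxylate (mixture of stereoisomers and enol forms), via trimethyl 1-oxo-4-[(2-oxopyrrolidin-1-yl)methyl]pentane-1,2,5-tricarboxylate 9 (not isolated)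
Conditions: NaOMe (2.5 equiv), 8 (1.1 equiv), THF, 0 °C → reflux (MeOH distilled off); then 1 M HCl, 0 °C
Reagents that add atoms: none
Why: This is the double Claisen condensation of an adipic ester with an oxalic ester, the classical entry to 2,3-dioxocyclohexane-1,4-dicarboxylates. Methoxide generates an ester enolate of 7, most readily at the α-CH2 remote from the branch, which attacks one carbonyl of 8 and expels methoxide to give the α-oxalyl ester 9, held as its stabilised enolate. The remaining α-carbon is then deprotonated and attacks the terminal ester carbonyl of the oxalyl group in a 6-(enolexo)-exo-trig Dieckmann-type closure, which forms the second ring bond and the six-membered carbocycle. Every step is reversible, and the product is drained from the equilibria as the sparingly soluble disodium salt of the doubly enolized bis-β-keto ester, which is why more than two equivalents of base and removal of methanol are used. No stereocentre is set under control: the three sp3 ring CH centres of the keto form are enolizable, so 10 is expected as an equilibrating mixture, and all of them become sp2 in step 5. Two selectivities are needed. Cross-condensation must outrun the five-membered Dieckmann self-condensation of 7, which the high electrophilicity of the non-enolizable oxalate and slow addition of 7 to base and 8 at low temperature should secure; and acylation must occur at the ester α-carbons, not at the lactam α-CH2, which follows from the lower acidity of amide α-protons and from the ring-closed dienolate being the only thermodynamic sink. Because 8 is symmetrical, the branch in 7 raises no regiochemical question and both ester groups end up next to an oxygen-bearing carbon.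

Step 5
Reactants: 10 dimethyl 2,3-dioxo-5-[(2-oxopyrrolidin-1-yl)methyl]cyclohexane-1,4-dicarboxylate
Product: 12 dimethyl 2,3-dihydroxy-5-[(2-oxopyrrolidin-1-yl)methyl]benzene-1,4-dicarboxylate, via dimethyl 1-bromo-2,3-dioxo-5-[(2-oxopyrrolidin-1-yl)methyl]cyclohexane-1,4-dicarboxylate 11 (not isolated)
Conditions: Br2 (1.0 equiv), AcOH, 10 °C → 60 °C, N2
Reagents that add atoms: none
Why: Halogenative aromatisation: electrophilic α-bromination of the enolized β-keto ester gives 11, which loses HBr and enolizes to the catechol, so one equivalent of Br2 supplies the single two-electron oxidation required. This is the known conversion of 2,3-dioxocyclohexane-1,4-dicarboxylates into 2,3-dihydroxyterephthalates, and any further ring bromination would fall on C6, which is to carry bromine anyway.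

Step 6
Reactants: 12 dimethyl 2,3-dihydroxy-5-[(2-oxopyrrolidin-1-yl)methyl]benzene-1,4-dicarboxylate
Product: 13 2,3-dihydroxy-5-[(2-oxopyrrolidin-1-yl)methyl]benzene-1,4-dicarboxylic acid
Conditions: LiOH (6 equiv), THF/MeOH/H2O, 60 °C, N2; then 2 M HCl to pH 1
Reagents that add atoms: lithium hydroxide, [Li+].[OH-]; water, O
Why: Saponification of the two aryl methyl esters by acyl–oxygen cleavage. The tertiary γ-lactam is much less electrophilic than the esters, and exclusion of air protects the catecholate from autoxidation.

Step 7
Reactants: 13 2,3-dihydroxy-5-[(2-oxopyrrolidin-1-yl)methyl]benzene-1,4-dicarboxylic acid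
Product: 16 1-[(2,3,6-tribromo-4,5-dihydroxyphenyl)methyl]pyrrolidin-2-one, via 5-bromo-2,3-dihydroxy-6-[(2-oxopyrrolidin-1-yl)methyl]benzene-1,4-dicarboxylic acid 14 (not isolated), via 2,4-dibromo-5,6-dihydroxy-3-[(2-oxopyrrolidin-1-yl)methyl]benzoic acid 15 (not isolated)
Conditions: Br2 (3.1 equiv), AcOH/H2O, 0 °C → rt; then aq. NaHSO3
Reagents that add atoms: bromine, BrBr
Why: Electrophilic aromatic bromination at the free C6–H (para to the C3 hydroxyl) should come first, followed by ipso attack at each carboxyl-bearing carbon ortho to a hydroxyl; the resulting cyclohexadienone rearomatises by losing CO2, as in the bromodecarboxylation of salicylic and 4-hydroxybenzoic acid with bromine water. The order of the two ipso substitutions is presumed and either order leads to 16. The reductive quench destroys excess Br2 and returns any ortho-quinone to the catechol.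

## Compound list

1 | cyclohex-3-en-1-ylmethanamine (racemic) | NCC1CCC=CC1 | starting material
2 | 4-chlorobutanoyl chloride | O=C(Cl)CCCCl | starting material
3 | 4-chloro-N-(cyclohex-3-en-1-ylmethyl)butanamide (racemic; formed in the flask, not isolated) | O=C(CCCCl)NCC1CCC=CC1 | intermediate
4 | 1-(cyclohex-3-en-1-ylmethyl)pyrrolidin-2-one (racemic) | O=C1CCCN1CC1CCC=CC1 | intermediate
5 | 1-[(7,8,9-trioxabicyclo[4.2.1]nonan-3-yl)methyl]pyrrolidin-2-one (ozonide of 4, mixture of stereoisomers; formed in the flask, not isolated) | O=C1CCCN1CC2CC3OOC(CC2)O3 | intermediate
6 | 3-[(2-oxopyrrolidin-1-yl)methyl]hexanedioic acid (racemic) | O=C(O)CCC(CN1CCCC1=O)CC(=O)O | intermediate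
7 | dimethyl 3-[(2-oxopyrrolidin-1-yl)methyl]hexanedioate (racemic) | COC(=O)CCC(CN1CCCC1=O)CC(=O)OC | intermediate
8 | dimethyl oxalate | COC(=O)C(=O)OC | starting material
9 | trimethyl 1-oxo-4-[(2-oxopyrrolidin-1-yl)methyl]pentane-1,2,5-tricarboxylate (mixture of stereoisomers; formed in the flask, not isolated) | COC(=O)C(=O)C(C(=O)OC)CC(CN1CCCC1=O)CC(=O)OC | intermediate
10 | dimethyl 2,3-dioxo-5-[(2-oxopyrrolidin-1-yl)methyl]cyclohexane-1,4-dicarboxylate (mixture of stereoisomers and enol forms) | COC(=O)C1CC(CN2CCCC2=O)C(C(=O)OC)C(=O)C1=O | intermediate
11 | dimethyl 1-bromo-2,3-dioxo-5-[(2-oxopyrrolidin-1-yl)methyl]cyclohexane-1,4-dicarboxylate (mixture of stereoisomers; formed in the flask, not isolated) | COC(=O)C1(Br)CC(CN2CCCC2=O)C(C(=O)OC)C(=O)C1=O | intermediate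
12 | dimethyl 2,3-dihydroxy-5-[(2-oxopyrrolidin-1-yl)methyl]benzene-1,4-dicarboxylate | COC(=O)c1cc(CN2CCCC2=O)c(C(=O)OC)c(O)c1O | intermediate
13 | 2,3-dihydroxy-5-[(2-oxopyrrolidin-1-yl)methyl]benzene-1,4-dicarboxylic acid | O=C(O)c1cc(CN2CCCC2=O)c(C(=O)O)c(O)c1O | intermediate
14 | 5-bromo-2,3-dihydroxy-6-[(2-oxopyrrolidin-1-yl)methyl]benzene-1,4-dicarboxylic acid (formed in the flask, not isolated) | O=C1CCCN1Cc1c(C(=O)O)c(O)c(O)c(C(=O)O)c1Br | intermediate
15 | 2,4-dibromo-5,6-dihydroxy-3-[(2-oxopyrrolidin-1-yl)methyl]benzoic acid (formed in the flask, not isolated) | O=C1CCCN1Cc1c(Br)c(O)c(O)c(C(=O)O)c1Br | intermediate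
16 | 1-[(2,3,6-tribromo-4,5-dihydroxyphenyl)methyl]pyrrolidin-2-one | O=C1CCCN1Cc1c(Br)c(O)c(O)c(Br)c1Br | target

## Step count and least certain steps

Total step count: 7. Longest linear sequence: 7 steps (1 → 16); dimethyl oxalate 8 enters at step 4.

Step 4 (key step). The most likely failures are three: intramolecular Dieckmann condensation of 7 to five-membered β-keto esters before the oxalate is engaged; stalling after the first acylation, because the second enolate must form at the more hindered α-carbon next to the branch; and competing C-acylation at the lactam α-position. All are plausible because every Claisen step is reversible and the outcome depends on the ring-closed dienolate being the deepest well. The fallback sets out from 7, closes the ring across the other pair of carbons and comes back to the route at 16. Rühlmann acyloin condensation (Na, Me3SiCl, toluene, reflux) would give 1-{[3,4-bis(trimethylsilyloxy)cyclohex-3-en-1-yl]methyl}pyrrolidin-2-one F1. Br2 in CH2Cl2 at low temperature would oxidise it to 4-[(2-oxopyrrolidin-1-yl)methyl]cyclohexane-1,2-dione F2. Dehydrogenation over 10% Pd/C in refluxing p-cymene would give 1-[(3,4-dihydroxyphenyl)methyl]pyrrolidin-2-one F3. Br2 (3 equiv) in AcOH would then brominate all three free ring positions to give 16.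

Step 7. Aqueous bromine may oxidise the catechol to the ortho-quinone. The second ipso substitution may also stall, because each bromine that enters makes the ring poorer. A further possibility is ipso attack at C1, para to the C4 hydroxyl, with loss of the side chain. The fallback sets out from 13, uses bromine only for ordinary substitution of ring hydrogens, and comes back at 16. One equivalent of Br2 in AcOH would brominate C6–H to give the bromo diacid 14, which would here be isolated. With bromine at C6 each carboxyl group is flanked on both sides and twisted out of the ring plane, which should ease thermal protodecarboxylation of the two salicylic-type acids (quinoline, about 200 °C, N2) to 1-[(2-bromo-4,5-dihydroxyphenyl)methyl]pyrrolidin-2-one F4. Br2 (2 equiv) in AcOH would then enter the two remaining ring positions, each ortho to a hydroxyl, to give 16.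

Step 6. The ester at C2 is flanked by a hydroxyl and the CH2N group, so acyl–oxygen hydrolysis may be slow. The forcing conditions this invites may in turn lead to hydroxide opening of the lactam and autoxidation of the catecholate. The fallback sets out from 12 and comes back at 13. Nucleophilic demethylation by alkyl–oxygen cleavage (LiI, EtOAc, reflux, then dilute HCl) attacks the methyl groups and is insensitive to the ortho substituents and to the lactam. It makes no new compound.

Step 5. Bromination may occur at ring positions from which HBr cannot be lost productively, or more than one bromine may be taken up, so that the aromatisation gives mixtures; dehydrobromination of 11 may also be incomplete at moderate temperature. The fallback sets out from 10 and comes back at 12. Catalytic dehydrogenation (10% Pd/C, refluxing p-cymene, N2) removes the two hydrogens without any halogen. It makes no new compound.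

## Further compounds

F1 | step 4 | 1-{[3,4-bis(trimethylsilyloxy)cyclohex-3-en-1-yl]methyl}pyrrolidin-2-one (racemic) | C[Si](C)(C)OC1=C(O[Si](C)(C)C)CC(CN2CCCC2=O)CC1
F2 | step 4 | 4-[(2-oxopyrrolidin-1-yl)methyl]cyclohexane-1,2-dione (racemic) | O=C1CCCN1CC1CCC(=O)C(=O)C1
F3 | step 4 | 1-[(3,4-dihydroxyphenyl)methyl]pyrrolidin-2-one | O=C1CCCN1Cc1ccc(O)c(O)c1
F4 | step 7 | 1-[(2-bromo-4,5-dihydroxyphenyl)methyl]pyrrolidin-2-one | O=C1CCCN1Cc1cc(O)c(O)cc1Br
F0 | step 6 | none | none
F0 | step 5 | none | none
A1 | alternative 1 | 1-[(2,3,6-tribromo-4,5-dimethoxyphenyl)methyl]pyrrolidin-2-one | O=C1CCCN1Cc1c(Br)c(OC)c(OC)c(Br)c1Br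
A2 | alternative 1 | 2,5-dibromo-3,4-dimethoxythiophene 1,1-dioxide | COC1=C(Br)S(=O)(=O)C(Br)=C1OC
A3 | alternative 1 | 1-(3-bromoprop-2-yn-1-yl)pyrrolidin-2-one | O=C1CCCN1CC#CBr
A4 | alternative 2 | 1-[(3,4-dihydroxyphenyl)methyl]pyrrolidin-2-one | O=C1CCCN1Cc1ccc(O)c(O)c1
A5 | alternative 2 | 1-[(5-acetylfuran-2-yl)methyl]pyrrolidin-2-one | CC(=O)c1ccc(CN2CCCC2=O)o1
A7 | alternative 2 | 1-(2,5,6-trioxoheptyl)pyrrolidin-2-one | CC(=O)C(=O)CCC(=O)CN1CCCC1=O
A6 | alternative 3 | 1-{[3,4-bis(trimethylsilyloxy)cyclohex-3-en-1-yl]methyl}pyrrolidin-2-one (racemic) | C[Si](C)(C)OC1=C(O[Si](C)(C)C)CC(CN2CCCC2=O)CC1
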